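**Retrosynthetic overview**
1. The last C–C bond is a Morita–Baylis–Hillman hydroxymethylation at C2 of a cyclohept-2-enone.
2. Key step: that cyclohept-2-enone comes from a fully substituted cyclohexanone by one-carbon ring expansion (Me3SiCHN2 homologation with 1,2-alkyl shift, then Brook shift and Saegusa oxidation). The six-membered ring is that of p-cresol; the seven-membered ring is made from it second to last.
3. The side-chain carbinol comes from an asymmetric isopropenylation of an aldehyde; the aldehyde and the quaternary centre come from an MHAT–Giese addition of a 4-methylcyclohex-3-enone to acrolein, anti to the neighbouring alkenyl group.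
4. The (E)-enol ester comes from an (E)-vinylsilane (iododesilylation, Cu C–O coupling); SmI2 removes a temporary methoxy group.
5. The two ring CH stereocentres come from a new Rh-catalysed desymmetrising alkenylation/acetonylation of 4-methoxy-4-methylcyclohexadienone.

Assumption: Schwartz's reagent, 2-nitropropene and Me3SiCHN2 are taken as purchasable; the epimer mixture at the methoxy-bearing carbon of 6–11 is carried on because step 5 erases that centre.

**Step 1**
Reactants: 1 4-methylphenol (p-cresol)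
Product: 2 4-methoxy-4-methylcyclohexa-2,5-dien-1-one
Conditions: PhI(OAc)2, MeOH, 0 °C
Reagents that add atoms: methanol (CO)
Why: Hypervalent-iodine oxidative dearomatisation, in which methanol traps the oxidised phenol at the methyl-bearing para carbon to give the achiral p-quinol methyl ether.

**Step 2**
Reactants: 2 4-methoxy-4-methylcyclohexa-2,5-dien-1-one; 3 ethynyltrimethylsilane; 4 2-nitropropene
Product: 8 (4RS,5R,6S)-4-methoxy-4-methyl-6-(2-oxopropyl)-5-[(E)-2-(trimethylsilyl)ethenyl]cyclohex-2-en-1-one, via alkenylzirconocene 5 (not isolated), via zirconium dienolate 6 (not isolated), via zirconium nitronate 7 (not isolated)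
Conditions: 3, Cp2Zr(H)Cl, THF, rt; then 2, [Rh(cod)(MeCN)2]BF4 (5 mol%), (R)-BINAP (6 mol%), rt; then 4, −78 to 0 °C; then 3 M HCl, 0 °C
Reagents that add atoms: water (O)
Why: Proposed new method: Rh(I)/(R)-BINAP transfers the alkenyl group from zirconium to one enantiotopic enone of the prochiral dienone under catalyst control (the facial sense that gives (R)-3-substituted cyclohexanones from cyclohexenone, assigned by analogy), the zirconium dienolate is nucleophilic only at C6 and adds to 2-nitropropene anti to the new alkenyl group (trans), and Nef hydrolysis of the nitronate unveils the acetonyl ketone, while the C4 epimer ratio does not matter; the closest known reactions are the Rh/BINAP alkenylzirconocene 1,4-addition with enolate trapping on simple cycloalkenones, the Rh-catalysed desymmetrisation of cyclohexadienones with arylboron reagents and the nitroalkene acetonylation of enolates, whose combination on a 4,4-disubstituted cyclohexadienone has not been shown.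

**Step 3**
Reactants: 8 (4RS,5R,6S)-4-methoxy-4-methyl-6-(2-oxopropyl)-5-[(E)-2-(trimethylsilyl)ethenyl]cyclohex-2-en-1-one
Product: 9 (4RS,5R,6S)-5-[(E)-2-iodoethenyl]-4-methoxy-4-methyl-6-(2-oxopropyl)cyclohex-2-en-1-one
Conditions: NIS, (CF3)2CHOH, 0 °C
Reagents that add atoms: N-iodosuccinimide (O=C1CCC(=O)N1I)
Why: Electrophilic ipso-iododesilylation of the vinylsilane through a β-silyl cation proceeds with retention of the E geometry and leaves the electron-poor enone alone.

**Step 4**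
Reactants: 9 (4RS,5R,6S)-5-[(E)-2-iodoethenyl]-4-methoxy-4-methyl-6-(2-oxopropyl)cyclohex-2-en-1-one; 10 3-methylbut-2-enoic acid
Product: 11 (E)-2-[(1S,2RS,6S)-2-methoxy-2-methyl-5-oxo-6-(2-oxopropyl)cyclohex-3-en-1-yl]ethenyl 3-methylbut-2-enoate
Conditions: CuI (10 mol%), 3,4,7,8-tetramethyl-1,10-phenanthroline (20 mol%), Cs2CO3 (1 equiv), toluene, 80 °C
Reagents that add atoms: none
Why: Ullmann-type Cu(I)-catalysed C–O coupling of the alkenyl iodide with the carboxylate retains the alkene geometry, and the medium is only carboxylate-basic so the 1,4-diketone does not aldolise.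

**Step 5**
Reactants: 11 (E)-2-[(1S,2RS,6S)-2-methoxy-2-methyl-5-oxo-6-(2-oxopropyl)cyclohex-3-en-1-yl]ethenyl 3-methylbut-2-enoate
Product: 12 (E)-2-[(1S,6S)-2-methyl-5-oxo-6-(2-oxopropyl)cyclohex-2-en-1-yl]ethenyl 3-methylbut-2-enoate
Conditions: SmI2 (2.5 equiv), THF–MeOH, −78 °C
Reagents that add atoms: none
Why: Two-electron reduction of the enone by SmI2 and β-elimination of the γ-methoxide (vinylogous reductive deoxygenation) give a samarium dienolate that is protonated kinetically at the α-carbon, so both epimers converge on the deconjugated 4-methylcyclohex-3-enone with the two CH stereocentres untouched.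

**Step 6**
Reactants: 12 (E)-2-[(1S,6S)-2-methyl-5-oxo-6-(2-oxopropyl)cyclohex-2-en-1-yl]ethenyl 3-methylbut-2-enoate; 13 acrolein
Product: 14 (E)-2-[(1S,2S,6S)-2-methyl-5-oxo-6-(2-oxopropyl)-2-(3-oxopropyl)cyclohexyl]ethenyl 3-methylbut-2-enoate
Conditions: Fe(acac)3 (30 mol%), PhSiH2(Oi-Pr), EtOH, rt
Reagents that add atoms: none
Why: Fe–H hydrogen-atom transfer (Mukaiyama-type MHAT, reductive olefin coupling) puts H on the CH end of the trisubstituted alkene, and the tertiary radical, whose neighbouring alkenyl group sits pseudo-axial to avoid A1,2 strain with the methyl group, adds to acrolein (Giese addition) anti to that group, which sets the quaternary centre with the chain trans and the methyl cis to the alkenyl substituent.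

**Step 7**
Reactants: 14 (E)-2-[(1S,2S,6S)-2-methyl-5-oxo-6-(2-oxopropyl)-2-(3-oxopropyl)cyclohexyl]ethenyl 3-methylbut-2-enoate; 15 2-bromopropene
Product: 16 (E)-2-[(1S,2S,6S)-2-methyl-2-[(3R)-4-methyl-3-(trimethylsilyloxy)pent-4-en-1-yl]-5-oxo-6-(2-oxopropyl)cyclohexyl]ethenyl 3-methylbut-2-enoate
Conditions: CrCl2 (10 mol%), chiral Kishi sulfonamide ligand (12 mol%), NiCl2·DMP (2 mol%), Mn, Me3SiCl, MeCN, rt
Reagents that add atoms: chlorotrimethylsilane (C[Si](C)(C)Cl)
Why: Catalytic asymmetric Nozaki–Hiyama–Kishi alkenylation, in which the ligand-bound isopropenylchromium(III) adds only to the aldehyde, on its Si face under reagent control (ligand antipode chosen for this), to give the (R)-carbinol, released from chromium as the TMS ether that protects it in step 8.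

**Step 8**
Reactants: 16 (E)-2-[(1S,2S,6S)-2-methyl-2-[(3R)-4-methyl-3-(trimethylsilyloxy)pent-4-en-1-yl]-5-oxo-6-(2-oxopropyl)cyclohexyl]ethenyl 3-methylbut-2-enoate
Product: 19 (E)-2-[(1S,2S,7S)-2-methyl-2-[(3R)-4-methyl-3-(trimethylsilyloxy)pent-4-en-1-yl]-6-oxo-7-(2-oxopropyl)cyclohept-4-en-1-yl]ethenyl 3-methylbut-2-enoate, via alpha-silyl cycloheptanone 17 (not isolated), via enol silane 18 (not isolated)
Conditions: Me3SiCHN2 (1.2 equiv), Sc(OTf)3 (10 mol%), toluene, −20 °C to rt; then Pd(OAc)2 (1.1 equiv), MeCN, rt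
Reagents that add atoms: (trimethylsilyl)diazomethane (C[Si](C)(C)C=[N+]=[N-])
Why: Lewis-acid-catalysed diazoalkane–ketone homologation (Tiffeneau–Demjanov-type 1,2-shift) in which Me3SiCHN2 adds to the Sc-activated ring ketone (expected to be more reactive than the acyclic methyl ketone), the unsubstituted α-CH2 migrates anti-periplanar to N2 in preference to the hindered α-CH, a 1,3-Brook shift gives the regiodefined enol silane and Saegusa–Ito oxidation makes the cyclohept-2-enone, none of which touches a stereocentre.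

**Step 9**
Reactants: 19 (E)-2-[(1S,2S,7S)-2-methyl-2-[(3R)-4-methyl-3-(trimethylsilyloxy)pent-4-en-1-yl]-6-oxo-7-(2-oxopropyl)cyclohept-4-en-1-yl]ethenyl 3-methylbut-2-enoate
Product: 21 (E)-2-[(1S,2S,7S)-2-[(3R)-3-hydroxy-4-methylpent-4-en-1-yl]-5-(hydroxymethyl)-2-methyl-6-oxo-7-(2-oxopropyl)cyclohept-4-en-1-yl]ethenyl 3-methylbut-2-enoate (CNP0257974.1), via trimethylsilyl ether 20 (not isolated)
Conditions: 37% aq. HCHO, DMAP (30 mol%), THF–H2O, rt; then 0.5 M HCl
Reagents that add atoms: formaldehyde (C=O)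
Why: Morita–Baylis–Hillman reaction in which DMAP adds reversibly to the unhindered β-carbon, the enolate is hydroxymethylated at C2 and DMAP is expelled, the epimerisable centre next to the ketone stays trans to its neighbour, and the dilute-acid work-up removes the TMS ether.

**Compound list**
1 | 4-methylphenol (p-cresol) | Cc1ccc(O)cc1 | starting material
2 | 4-methoxy-4-methylcyclohexa-2,5-dien-1-one | COC1(C)C=CC(=O)C=C1 | intermediate
3 | ethynyltrimethylsilane | C#C[Si](C)(C)C | starting material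
4 | 2-nitropropene | C=C(C)[N+](=O)[O-] | starting material
5 | chlorobis(cyclopentadienyl)[(E)-2-(trimethylsilyl)ethenyl]zirconium | C[Si](C)(C)/C=C/[Zr](Cl)(C1C=CC=C1)C1C=CC=C1 | intermediate
6 | chlorobis(cyclopentadienyl)zirconium (3R,4RS)-4-methoxy-4-methyl-3-[(E)-2-(trimethylsilyl)ethenyl]cyclohexa-1,5-dien-1-olate | COC1(C)C=CC(O[Zr](Cl)(C2C=CC=C2)C2C=CC=C2)=C[C@@H]1/C=C/[Si](C)(C)C | intermediate
7 | zirconium nitronate (aci-nitro O–ZrCp2Cl) of (4RS,5R,6S)-4-methoxy-4-methyl-6-(2-nitropropyl)-5-[(E)-2-(trimethylsilyl)ethenyl]cyclohex-2-en-1-one | COC1(C)C=CC(=O)[C@@H](CC(C)=[N+]([O-])O[Zr](Cl)(C2C=CC=C2)C2C=CC=C2)[C@@H]1/C=C/[Si](C)(C)C | intermediate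
8 | (4RS,5R,6S)-4-methoxy-4-methyl-6-(2-oxopropyl)-5-[(E)-2-(trimethylsilyl)ethenyl]cyclohex-2-en-1-one | COC1(C)C=CC(=O)[C@@H](CC(C)=O)[C@@H]1/C=C/[Si](C)(C)C | intermediate
9 | (4RS,5R,6S)-5-[(E)-2-iodoethenyl]-4-methoxy-4-methyl-6-(2-oxopropyl)cyclohex-2-en-1-one | COC1(C)C=CC(=O)[C@@H](CC(C)=O)[C@@H]1/C=C/I | intermediate
10 | 3-methylbut-2-enoic acid (senecioic acid) | CC(C)=CC(=O)O | starting material
11 | (E)-2-[(1S,2RS,6S)-2-methoxy-2-methyl-5-oxo-6-(2-oxopropyl)cyclohex-3-en-1-yl]ethenyl 3-methylbut-2-enoate | COC1(C)C=CC(=O)[C@@H](CC(C)=O)[C@@H]1/C=C/OC(=O)C=C(C)C | intermediate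
12 | (E)-2-[(1S,6S)-2-methyl-5-oxo-6-(2-oxopropyl)cyclohex-2-en-1-yl]ethenyl 3-methylbut-2-enoate | CC1=CCC(=O)[C@@H](CC(C)=O)[C@@H]1/C=C/OC(=O)C=C(C)C | intermediate
13 | acrolein | C=CC=O | starting material
14 | (E)-2-[(1S,2S,6S)-2-methyl-5-oxo-6-(2-oxopropyl)-2-(3-oxopropyl)cyclohexyl]ethenyl 3-methylbut-2-enoate | O=CCC[C@@]1(C)CCC(=O)[C@@H](CC(C)=O)[C@@H]1/C=C/OC(=O)C=C(C)C | intermediate
15 | 2-bromopropene | C=C(C)Br | starting material
16 | (E)-2-[(1S,2S,6S)-2-methyl-2-[(3R)-4-methyl-3-(trimethylsilyloxy)pent-4-en-1-yl]-5-oxo-6-(2-oxopropyl)cyclohexyl]ethenyl 3-methylbut-2-enoate | C=C(C)[C@H](O[Si](C)(C)C)CC[C@@]1(C)CCC(=O)[C@@H](CC(C)=O)[C@@H]1/C=C/OC(=O)C=C(C)C | intermediate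
17 | (E)-2-[(1S,2S,7S)-2-methyl-2-[(3R)-4-methyl-3-(trimethylsilyloxy)pent-4-en-1-yl]-6-oxo-7-(2-oxopropyl)-5-(trimethylsilyl)cycloheptyl]ethenyl 3-methylbut-2-enoate (C5 epimers) | C=C(C)[C@H](O[Si](C)(C)C)CC[C@@]1(C)CCC([Si](C)(C)C)C(=O)[C@@H](CC(C)=O)[C@@H]1/C=C/OC(=O)C=C(C)C | intermediate
18 | (E)-2-[(1S,2R,7S)-2-methyl-2-[(3R)-4-methyl-3-(trimethylsilyloxy)pent-4-en-1-yl]-7-(2-oxopropyl)-6-(trimethylsilyloxy)cyclohept-5-en-1-yl]ethenyl 3-methylbut-2-enoate (same geometry as 16; the C2 descriptor changes by CIP priority only) | C=C(C)[C@H](O[Si](C)(C)C)CC[C@@]1(C)CCC=C(O[Si](C)(C)C)[C@@H](CC(C)=O)[C@@H]1/C=C/OC(=O)C=C(C)C | intermediate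
19 | (E)-2-[(1S,2S,7S)-2-methyl-2-[(3R)-4-methyl-3-(trimethylsilyloxy)pent-4-en-1-yl]-6-oxo-7-(2-oxopropyl)cyclohept-4-en-1-yl]ethenyl 3-methylbut-2-enoate | C=C(C)[C@H](O[Si](C)(C)C)CC[C@@]1(C)CC=CC(=O)[C@@H](CC(C)=O)[C@@H]1/C=C/OC(=O)C=C(C)C | intermediate
20 | (E)-2-[(1S,2S,7S)-5-(hydroxymethyl)-2-methyl-2-[(3R)-4-methyl-3-(trimethylsilyloxy)pent-4-en-1-yl]-6-oxo-7-(2-oxopropyl)cyclohept-4-en-1-yl]ethenyl 3-methylbut-2-enoate | C=C(C)[C@H](O[Si](C)(C)C)CC[C@@]1(C)CC=C(CO)C(=O)[C@@H](CC(C)=O)[C@@H]1/C=C/OC(=O)C=C(C)C | intermediate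
21 | (E)-2-[(1S,2S,7S)-2-[(3R)-3-hydroxy-4-methylpent-4-en-1-yl]-5-(hydroxymethyl)-2-methyl-6-oxo-7-(2-oxopropyl)cyclohept-4-en-1-yl]ethenyl 3-methylbut-2-enoate (CNP0257974.1) | C=C(C)[C@H](O)CC[C@@]1(C)CC=C(CO)C(=O)[C@@H](CC(C)=O)[C@@H]1/C=C/OC(=O)C=C(C)C | target

**Step count and risks**
Total steps: 9. Longest linear sequence: 9 (p-cresol to target; every other building block enters directly).

The three steps most likely to fail:

Step 2 (the proposed new coupling). The alkenyl transfer to a dienone whose β-carbon sits next to a quaternary centre may be slow, and the zirconium dienolate may not add cleanly to the nitroalkene. The fallback uses known chemistry, sets out from 2 and 3 and returns at 8. Zirconium-catalysed hydroboration of 3 with pinacolborane gives (E)-2-(trimethylsilyl)ethenylboronic acid pinacol ester F1. Hayashi–Miyaura Rh(I)/(R)-BINAP 1,4-addition of F1 to 2 (dioxane–H2O, cat. KOH) gives the β-alkenyl enone F2 as its C4 epimers. LDA (THF, −78 °C) gives the lithium dienolate F3, Michael addition to 4 gives the lithium nitronate F4, and cold 3 M HCl (Nef) gives 8.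

Step 6 (MHAT–Giese addition). The facial selectivity at the tertiary radical rests on one neighbouring substituent and may be only moderate, and the β,γ-enone can isomerise into conjugation. The fallback sets out from 12 and returns at 19; it expands the ring first and forms the quaternary centre by a polar 1,6-addition. Me3SiCHN2/Sc(OTf)3 gives the enol silane F5 and Pd(OAc)2 the cyclohepta-2,4-dienone F6. Cu(I)-catalysed 1,6-addition of commercial 2-(1,3-dioxolan-2-yl)ethylmagnesium bromide (CuBr·SMe2, Me3SiCl, THF, −78 °C) anti to the alkenyl group, then DBU equilibration into conjugation, gives the enone acetal F7. Aqueous oxalic acid gives the aldehyde F8, and the Ni/Cr isopropenylation of step 7 with 15 then gives 19.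

Step 8 (ring expansion). The diazoalkane may also attack the methyl ketone, and the migration selectivity or the one-pot Saegusa oxidation may suffer in so functionalised a substrate. The fallback sets out from 11 and returns at 19; it uses an Ito–Saegusa cyclopropanol ring expansion that needs no addition to a ketone. The SmI2 reduction of step 5, quenched with Me3SiCl, gives the silyl dienol ether F9. Furukawa cyclopropanation (Et2Zn, CH2I2) of its enol-ether double bond gives the siloxycyclopropane F10. FeCl3 in DMF (β-scission of the cyclopropyloxy radical) gives the ring-expanded β-chloro ketone F11, and NaOAc in MeOH eliminates HCl to the dienone F6, which goes on through F7 and F8 to 19 as described for step 6.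

**Further compounds**
F1 | step 2 | (E)-2-(trimethylsilyl)ethenylboronic acid pinacol ester | C[Si](C)(C)/C=C/B1OC(C)(C)C(C)(C)O1
F2 | step 2 | (4RS,5R)-4-methoxy-4-methyl-5-[(E)-2-(trimethylsilyl)ethenyl]cyclohex-2-en-1-one | COC1(C)C=CC(=O)C[C@@H]1/C=C/[Si](C)(C)C
F3 | step 2 | lithium (3R,4RS)-4-methoxy-4-methyl-3-[(E)-2-(trimethylsilyl)ethenyl]cyclohexa-1,5-dien-1-olate | COC1(C)C=CC(O[Li])=C[C@@H]1/C=C/[Si](C)(C)C
F4 | step 2 | lithium nitronate of (4RS,5R,6S)-4-methoxy-4-methyl-6-(2-nitropropyl)-5-[(E)-2-(trimethylsilyl)ethenyl]cyclohex-2-en-1-one | COC1(C)C=CC(=O)[C@@H](CC(C)=[N+]([O-])O[Li])[C@@H]1/C=C/[Si](C)(C)C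
F5 | step 6 | (E)-2-[(1S,7S)-2-methyl-7-(2-oxopropyl)-6-(trimethylsilyloxy)cyclohepta-2,5-dien-1-yl]ethenyl 3-methylbut-2-enoate | CC1=CCC=C(O[Si](C)(C)C)[C@@H](CC(C)=O)[C@@H]1/C=C/OC(=O)C=C(C)C
F6 | step 6 | (E)-2-[(1S,7S)-2-methyl-6-oxo-7-(2-oxopropyl)cyclohepta-2,4-dien-1-yl]ethenyl 3-methylbut-2-enoate | CC1=CC=CC(=O)[C@@H](CC(C)=O)[C@@H]1/C=C/OC(=O)C=C(C)C
F7 | step 6 | (E)-2-[(1S,2S,7S)-2-[2-(1,3-dioxolan-2-yl)ethyl]-2-methyl-6-oxo-7-(2-oxopropyl)cyclohept-4-en-1-yl]ethenyl 3-methylbut-2-enoate | C1COC(O1)CC[C@@]2(C)CC=CC(=O)[C@@H](CC(C)=O)[C@@H]2/C=C/OC(=O)C=C(C)C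
F8 | step 6 | (E)-2-[(1S,2S,7S)-2-methyl-6-oxo-7-(2-oxopropyl)-2-(3-oxopropyl)cyclohept-4-en-1-yl]ethenyl 3-methylbut-2-enoate | O=CCC[C@@]1(C)CC=CC(=O)[C@@H](CC(C)=O)[C@@H]1/C=C/OC(=O)C=C(C)C
F9 | step 8 | (E)-2-[(1S,6S)-2-methyl-6-(2-oxopropyl)-5-(trimethylsilyloxy)cyclohexa-2,4-dien-1-yl]ethenyl 3-methylbut-2-enoate | CC1=CC=C(O[Si](C)(C)C)[C@@H](CC(C)=O)[C@@H]1/C=C/OC(=O)C=C(C)C
F10 | step 8 | siloxycyclopropane from F9: the 1-(trimethylsilyloxy)bicyclo[4.1.0]hept-4-ene formed by CH2 addition to the enol-ether double bond (cyclopropane diastereomers) | CC1=CC2CC2(O[Si](C)(C)C)[C@@H](CC(C)=O)[C@@H]1/C=C/OC(=O)C=C(C)C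
F11 | step 8 | (E)-2-[(1S,7S)-4-chloro-2-methyl-6-oxo-7-(2-oxopropyl)cyclohept-2-en-1-yl]ethenyl 3-methylbut-2-enoate (C4 epimers) | CC1=CC(Cl)CC(=O)[C@@H](CC(C)=O)[C@@H]1/C=C/OC(=O)C=C(C)C
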